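**Retrosynthetic overview**
- Target ← global O-demethylation of its hexamethyl ether ← Heck coupling of a 5-chloro-2,3-diaryl-2,3-dihydrobenzofuran with 3,5-dimethoxystyrene.
- 5-Chlorodihydrobenzofuran ← key step: intramolecular diazine–alkyne [4+2] cycloaddition, then loss of N2, of a 3-chloro-6-alkoxypyridazine carrying a terminal alkyne in the alkoxy chain.
- Ring order: the three pendant aryl rings are bought; ring B (dihydrofuran) and ring A (benzo ring) are formed together in the key step.
- Pyridazinyl ether ← SNAr of an anti-1,2-diaryl homopropargylic alcohol on 3,6-dichloropyridazine.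
- Alcohol (both stereocentres) ← anti-selective SE2' addition of an axially chiral allenylzinc, made from an (S)-propargylic mesylate, to 3,4-dimethoxybenzaldehyde; mesylate ← asymmetric alkynylation of 3,5-dimethoxybenzaldehyde.

Assumption: (S,S)-ProPhenol is taken to direct Si-face alkynylation of aldehyde 1, giving S-configured 4; if the sense proves opposite, (R,R)-ProPhenol is used and nothing else changes.

**Route**

Step 1
Reactants: 1 3,5-dimethoxybenzaldehyde; 2 ethynyltrimethylsilane
Product: 4 (S)-1-(3,5-dimethoxyphenyl)prop-2-yn-1-ol, via TMS-alkynol 3 (not isolated)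
Conditions: 2 (3 equiv), Me2Zn (3 equiv), (S,S)-ProPhenol (10 mol%), Ph3P=O (20 mol%), toluene, 0 °C; then MeOH, K2CO3, rt; aq NH4Cl
Reagents that add atoms: none
Why: Dinuclear zinc–ProPhenol enantioselective alkynylation of the aryl aldehyde (Trost alkynylation) adds the alkynylzinc to the Si face and so sets the carbinol centre, and methanolysis of the C(sp)–Si bond in the same flask frees the terminal alkyne without touching that centre (the change of descriptor from R in 3 to S in 4 is only a CIP priority switch).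

Step 2
Reactants: 4 (S)-1-(3,5-dimethoxyphenyl)prop-2-yn-1-ol
Product: 5 (S)-1-(3,5-dimethoxyphenyl)prop-2-yn-1-yl methanesulfonate
Conditions: MsCl, Et3N, CH2Cl2, −78 °C, 30 min; cold aqueous work-up, used crude at once
Reagents that add atoms: methanesulfonyl chloride, CS(=O)(=O)Cl
Why: O-sulfonylation leaves the C–O stereocentre untouched (retention), and the two meta methoxy groups do not stabilise a benzylic cation, so the mesylate survives cold handling.

Step 3
Reactants: 5 (S)-1-(3,5-dimethoxyphenyl)prop-2-yn-1-yl methanesulfonate; 6 3,4-dimethoxybenzaldehyde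
Product: 7 (1S,2R)-1-(3,4-dimethoxyphenyl)-2-(3,5-dimethoxyphenyl)but-3-yn-1-ol
Conditions: Pd(OAc)2 (5 mol%), PPh3 (5 mol%), Et2Zn (3 equiv), THF, −78 → −20 °C; aq NH4Cl
Reagents that add atoms: none
Why: Marshall-type umpolung propargylation, in which zerovalent palladium displaces the mesylate anti (SN2'), transmetalation to zinc keeps the allene axis, and the allenylzinc adds to aldehyde 6 through a cyclic SE2' transition state on the zinc-bearing face, so C–O is replaced by C–C with net inversion (S in 5 becomes R at C2) while the chair with the two aryl groups turned apart gives the anti (1S) carbinol, any syn isomer being removed by chromatography.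

Step 4
Reactants: 7 (1S,2R)-1-(3,4-dimethoxyphenyl)-2-(3,5-dimethoxyphenyl)but-3-yn-1-ol; 8 3,6-dichloropyridazine
Product: 9 3-chloro-6-{[(1S,2R)-1-(3,4-dimethoxyphenyl)-2-(3,5-dimethoxyphenyl)but-3-yn-1-yl]oxy}pyridazine
Conditions: 8 (1.5 equiv), NaH (1.05 equiv), THF, 0 °C → rt
Reagents that add atoms: none
Why: SNAr of the sodium alkoxide on the doubly activated dichlorodiazine is fast at 0 °C, stops at mono-substitution because the new alkoxy group deactivates the second chloride, forms only an O–C(heteroaryl) bond so both stereocentres are untouched, and keeps the base exposure of the propargylic C–H short.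

Step 5
Reactants: 9 3-chloro-6-{[(1S,2R)-1-(3,4-dimethoxyphenyl)-2-(3,5-dimethoxyphenyl)but-3-yn-1-yl]oxy}pyridazine
Product: 11 (2S,3S)-5-chloro-2-(3,4-dimethoxyphenyl)-3-(3,5-dimethoxyphenyl)-2,3-dihydro-1-benzofuran, via diazabicyclic cycloadduct 10 (not isolated)
Conditions: degassed 1,2-dichlorobenzene (0.02 M), BHT (5 mol%), sealed tube, 200 °C, 12–24 h
Reagents that add atoms: none
Why: Intramolecular inverse-electron-demand Diels–Alder reaction of the tethered terminal alkyne across C3 and C6 of the chlorodiazine closes ring B and the carbocycle together, and retro-Diels–Alder loss of N2 aromatises the latter to ring A with chlorine fixed para to oxygen (C5), the anti-diaryl tether favouring the reactive rotamer and neither stereocentre taking part (the 1S,2R to 2S,3S change is again only a CIP priority switch at the former propargylic carbon).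

Step 6
Reactants: 11 (2S,3S)-5-chloro-2-(3,4-dimethoxyphenyl)-3-(3,5-dimethoxyphenyl)-2,3-dihydro-1-benzofuran; 12 3,5-dimethoxystyrene
Product: 13 (2S,3S)-2-(3,4-dimethoxyphenyl)-3-(3,5-dimethoxyphenyl)-5-[(E)-2-(3,5-dimethoxyphenyl)ethenyl]-2,3-dihydro-1-benzofuran
Conditions: Pd2(dba)3 (2.5 mol%), [HP(t-Bu)3]BF4 (10 mol%), Cy2NMe (1.5 equiv), 1,4-dioxane, 110 °C
Reagents that add atoms: none
Why: Mizoroki–Heck coupling of the electron-rich aryl chloride with a bulky trialkylphosphine on zerovalent palladium, where syn insertion and syn β-hydride elimination give the E-stilbene and the mild amine base leaves C2 and C3 alone.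

Step 7
Reactants: 13 (2S,3S)-2-(3,4-dimethoxyphenyl)-3-(3,5-dimethoxyphenyl)-5-[(E)-2-(3,5-dimethoxyphenyl)ethenyl]-2,3-dihydro-1-benzofuran
Product: 14 4-[(2S,3S)-3-(3,5-dihydroxyphenyl)-5-[(E)-2-(3,5-dihydroxyphenyl)ethenyl]-2,3-dihydro-1-benzofuran-2-yl]benzene-1,2-diol (CNP0207985.1)
Conditions: BBr3 (12 equiv), CH2Cl2, −78 → 0 °C; MeOH, then aq NaHCO3
Reagents that add atoms: none
Why: BBr3 cleavage of all six aryl methyl ethers (bromide SN2 at methyl on the boron-complexed ether) leaves the ring stereocentres, since C3 cannot ionise and any reversible C2–O ionisation recloses to the thermodynamically preferred trans isomer.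

**Compound list**
1 | 3,5-dimethoxybenzaldehyde | COc1cc(C=O)cc(OC)c1 | starting material
2 | ethynyltrimethylsilane | C#C[Si](C)(C)C | starting material
3 | (R)-1-(3,5-dimethoxyphenyl)-3-(trimethylsilyl)prop-2-yn-1-ol | C[Si](C)(C)C#C[C@H](O)c1cc(OC)cc(OC)c1 | intermediate
4 | (S)-1-(3,5-dimethoxyphenyl)prop-2-yn-1-ol | C#C[C@H](O)c1cc(OC)cc(OC)c1 | intermediate
5 | (S)-1-(3,5-dimethoxyphenyl)prop-2-yn-1-yl methanesulfonate | C#C[C@H](OS(C)(=O)=O)c1cc(OC)cc(OC)c1 | intermediate
6 | 3,4-dimethoxybenzaldehyde | COc1ccc(C=O)cc1OC | starting material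
7 | (1S,2R)-1-(3,4-dimethoxyphenyl)-2-(3,5-dimethoxyphenyl)but-3-yn-1-ol (anti) | C#C[C@H](c1cc(OC)cc(OC)c1)[C@@H](c1ccc(OC)c(OC)c1)O | intermediate
8 | 3,6-dichloropyridazine | Clc1ccc(Cl)nn1 | starting material
9 | 3-chloro-6-{[(1S,2R)-1-(3,4-dimethoxyphenyl)-2-(3,5-dimethoxyphenyl)but-3-yn-1-yl]oxy}pyridazine | C#C[C@H](c1cc(OC)cc(OC)c1)[C@@H](c1ccc(OC)c(OC)c1)Oc1ccc(Cl)nn1 | intermediate
10 | dihydrofuran-fused 2,3-diazabicyclo[2.2.2]octa-2,5,7-triene cycloadduct (Cl on one bridgehead, ether O on the other; either facial isomer, both lose N2 to 11) | C1=C2[C@H](c3cc(OC)cc(OC)c3)[C@@H](c3ccc(OC)c(OC)c3)OC24C=CC1(Cl)N=N4 | intermediate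
11 | (2S,3S)-5-chloro-2-(3,4-dimethoxyphenyl)-3-(3,5-dimethoxyphenyl)-2,3-dihydro-1-benzofuran (trans) | Clc1ccc2c(c1)[C@H](c1cc(OC)cc(OC)c1)[C@@H](c1ccc(OC)c(OC)c1)O2 | intermediate
12 | 3,5-dimethoxystyrene (1-ethenyl-3,5-dimethoxybenzene) | C=Cc1cc(OC)cc(OC)c1 | starting material
13 | (2S,3S)-2-(3,4-dimethoxyphenyl)-3-(3,5-dimethoxyphenyl)-5-[(E)-2-(3,5-dimethoxyphenyl)ethenyl]-2,3-dihydro-1-benzofuran | COc1cc(OC)cc(/C=C/c2ccc3c(c2)[C@H](c2cc(OC)cc(OC)c2)[C@@H](c2ccc(OC)c(OC)c2)O3)c1 | intermediate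
14 | 4-[(2S,3S)-3-(3,5-dihydroxyphenyl)-5-[(E)-2-(3,5-dihydroxyphenyl)ethenyl]-2,3-dihydro-1-benzofuran-2-yl]benzene-1,2-diol | Oc1cc(O)cc(/C=C/c2ccc3c(c2)[C@H](c2cc(O)cc(O)c2)[C@@H](c2ccc(O)c(O)c2)O3)c1 | target

**Totals**
Total step count: 7. Longest linear sequence: 7 (steps 1–7; the route is fully linear).

**Three steps most likely to fail, with fallbacks**

Step 3 may lose enantiopurity, because a 1-aryl allenylpalladium can racemise by exchange with zerovalent palladium before it reaches zinc, and the anti:syn ratio may be modest. The fallback sets out from 4 and comes back at 7. It moves the chirality transfer to a configurationally stable boron reagent. Alcohol 4 is converted with methyl chloroformate and pyridine into (S)-1-(3,5-dimethoxyphenyl)prop-2-yn-1-yl methyl carbonate F1. Anti-SN2' borylation (CuCl, NaOt-Bu, Xantphos, B2pin2, THF, rt; monovalent copper boryl) then gives the axially chiral (aS)-2-[3-(3,5-dimethoxyphenyl)propa-1,2-dien-1-yl]-4,4,5,5-tetramethyl-1,3,2-dioxaborolane F2. F2 adds to aldehyde 6 through a closed six-membered allenylboration transition state (toluene, 10 mol% diphenyl phosphate, 0 °C → rt), with the same net inversion and anti preference, to give 7.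

Step 5 may fail if, at about 200 °C, retro-ene loss of the chloropyridazinone or ionisation of the benzylic ether outruns the cycloaddition. The fallback sets out from 7 and comes back at 13. It lowers the barrier with a much more electron-poor diazine and builds the stilbene by olefination instead of Heck coupling. Alcohol 7 and 6-chloropyridazine-3-carbonitrile (N#Cc1ccc(Cl)nn1) with NaH in THF at −20 °C give 6-{[(1S,2R)-1-(3,4-dimethoxyphenyl)-2-(3,5-dimethoxyphenyl)but-3-yn-1-yl]oxy}pyridazine-3-carbonitrile F3. Heating F3 in chlorobenzene at about 130–150 °C passes through the cyano-substituted diazabicyclic cycloadduct F4 and, after loss of N2, gives (2S,3S)-2-(3,4-dimethoxyphenyl)-3-(3,5-dimethoxyphenyl)-2,3-dihydro-1-benzofuran-5-carbonitrile F5. Reduction with i-Bu2AlH (CH2Cl2, −78 °C, then aqueous acid) gives (2S,3S)-2-(3,4-dimethoxyphenyl)-3-(3,5-dimethoxyphenyl)-2,3-dihydro-1-benzofuran-5-carbaldehyde F6. Horner–Wadsworth–Emmons olefination of F6 with diethyl (3,5-dimethoxybenzyl)phosphonate (CCOP(=O)(Cc1cc(OC)cc(OC)c1)OCC) and NaH in THF gives the E-stilbene 13.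

Step 7 may fail because the strong Lewis acid and the HBr it generates can attack the electron-rich stilbene (cationic cyclisation onto the resorcinol ring, hydrobromination) on top of opening the dihydrofuran. The fallback sets out from 11 and comes back at 14. It demethylates before the stilbene exists and finishes with a mild ester cleavage. Chloride 11 with BBr3 in CH2Cl2 gives 4-[(2S,3S)-5-chloro-3-(3,5-dihydroxyphenyl)-2,3-dihydro-1-benzofuran-2-yl]benzene-1,2-diol F7. Acetylation (Ac2O, pyridine) gives the tetraacetate of that tetraphenol F8. Heck coupling of F8 with 3,5-diacetoxystyrene (C=Cc1cc(OC(C)=O)cc(OC(C)=O)c1) under the step 6 catalyst gives the hexaacetate of the target F9. Methanolysis of F9 (NH4OAc, aqueous MeOH, rt, argon) releases 14.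

**Further compounds**
F1 | step 3 | (S)-1-(3,5-dimethoxyphenyl)prop-2-yn-1-yl methyl carbonate | C#C[C@H](OC(=O)OC)c1cc(OC)cc(OC)c1
F2 | step 3 | (aS)-2-[3-(3,5-dimethoxyphenyl)propa-1,2-dien-1-yl]-4,4,5,5-tetramethyl-1,3,2-dioxaborolane | [H]C(B1OC(C)(C)C(C)(C)O1)=[C@]=C([H])c1cc(OC)cc(OC)c1
F3 | step 5 | 6-{[(1S,2R)-1-(3,4-dimethoxyphenyl)-2-(3,5-dimethoxyphenyl)but-3-yn-1-yl]oxy}pyridazine-3-carbonitrile | C#C[C@H](c1cc(OC)cc(OC)c1)[C@@H](c1ccc(OC)c(OC)c1)Oc1ccc(C#N)nn1
F4 | step 5 | cyano-substituted diazabicyclic cycloadduct (transient; either facial isomer) | C1=C2[C@H](c3cc(OC)cc(OC)c3)[C@@H](c3ccc(OC)c(OC)c3)OC24C=CC1(C#N)N=N4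
F5 | step 5 | (2S,3S)-2-(3,4-dimethoxyphenyl)-3-(3,5-dimethoxyphenyl)-2,3-dihydro-1-benzofuran-5-carbonitrile | N#Cc1ccc2c(c1)[C@H](c1cc(OC)cc(OC)c1)[C@@H](c1ccc(OC)c(OC)c1)O2
F6 | step 5 | (2S,3S)-2-(3,4-dimethoxyphenyl)-3-(3,5-dimethoxyphenyl)-2,3-dihydro-1-benzofuran-5-carbaldehyde | O=Cc1ccc2c(c1)[C@H](c1cc(OC)cc(OC)c1)[C@@H](c1ccc(OC)c(OC)c1)O2
F7 | step 7 | 4-[(2S,3S)-5-chloro-3-(3,5-dihydroxyphenyl)-2,3-dihydro-1-benzofuran-2-yl]benzene-1,2-diol | Clc1ccc2c(c1)[C@H](c1cc(O)cc(O)c1)[C@@H](c1ccc(O)c(O)c1)O2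
F8 | step 7 | 4-[(2S,3S)-5-chloro-3-(3,5-diacetoxyphenyl)-2,3-dihydro-1-benzofuran-2-yl]-1,2-phenylene diacetate | Clc1ccc2c(c1)[C@H](c1cc(OC(C)=O)cc(OC(C)=O)c1)[C@@H](c1ccc(OC(C)=O)c(OC(C)=O)c1)O2
F9 | step 7 | hexaacetate of 14 | CC(=O)Oc1cc(OC(C)=O)cc(/C=C/c2ccc3c(c2)[C@H](c2cc(OC(C)=O)cc(OC(C)=O)c2)[C@@H](c2ccc(OC(C)=O)c(OC(C)=O)c2)O3)c1
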